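The numbers are those of an exercise; the result is computed.

Each unit of product in this flask sets free one acid, and something must take that acid.

electrophile 0.40 M; nucleophile 2.00 equiv; free base 2.00 equiv; time 25 min

    electrophile + nucleophile ⇌ acid set free + product (K1 = 0.59, k1 = 2.2 M⁻¹ min⁻¹)
    nucleophile + acid set free ⇌ protonated nucleophile, settled at all times (K2 = 220 M⁻¹)
    acid set free + free base ⇌ salt of the base (K3 = 12 M⁻¹, k3 = 2.2 M⁻¹ min⁻¹)
    electrophile ⇌ dormant form (K4 = 0.76, k4 = 0.0042 min⁻¹)

* part of the electrophile that has reacted at 25 min
* share of the unused nucleophile that is free and not bound as protonated nucleophile, at 25 min

- what has gone from electrophile into another species counts as reacted, even if it can come back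
- run time (flask): 25 min

Does the substitution reach balance? Its forward half-life of 0.39 min is far shorter than the run of 25 min, so I treat it under thermodynamic control, not kinetic. The electrophile's forward half-life by the step into the dormant form, 170 min, is longer than the run, so I set that step aside.

Where does the balance lie? Multiplying the constants of the first two steps gives 130 M⁻¹. I call this the buffered constant: at balance it equals c(product) times c(protonated nucleophile), over c(electrophile) times c(nucleophile) squared. I leave the base aside at first, so each electrophile used costs about two nucleophiles: one reacts and one binds the acid. The charge is twice the electrophile, so c(nucleophile) stays twice c(electrophile). A first guess, with full product on top, gives c(electrophile) = 0.0675 M. One repeat gives 0.0597 M. So with the base left aside, I reckon c at 85.1 % and fr at 26.0 %.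

Does the base matter? At that balance c(acid set free) is 0.0130 M. The free base would then hold 0.108 M of salt. At the forward rate with that c(acid set free) and the base as charged, the way back not counted, that much takes 4.72 min, shorter than the run. So I expect acid to move on to the base, nucleophile to come free, and both answers to lie above my values. My reckoning stops there.

The forecast goes further, with 91.5 % and 33 %. Of the nucleophile it says “so it buffers the acid and limits conversion”.

The flask gives 91.8 % and 35.5 %, both above my values, and the forecast stands. The flask's c moves by 5 points at 1.74 equiv or 2.49 equiv of nucleophile, all else held. At 25.0 min the flask's quotient reads 130 M⁻¹, against the buffered constant of 130 M⁻¹. With the base left aside, the neighbour with 3.40 equiv of nucleophile keeps about 0.560 M of it beyond the two used per electrophile. With product near 0.40 M, the constant puts c(electrophile) at 0.003925 M, which is 0.981 % of the charge. That neighbour holds 0.78 % of its electrophile, with c at 99.2 %.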